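**Retrosynthetic overview**
- The butenolide is opened at its lactone acyl C–O bond. Behind that bond lies only a reversible aldol C–C bond, so the target falls apart into a hexafluoroisopropyl 4-hydroxyphenylpyruvate (acyl donor) and a methyl chromanylpyruvate (acceptor). The ring closure is meant to decide both cross-selectivity and the quaternary stereocentre.
- The methyl chromanylpyruvate comes from the chromanol aldehyde by olefination with a Boc-phosphonoglycinate and hydrolysis. The aldehyde comes from the nitrile.
- The chroman C3–O bond (3S) is made by Jacobsen–Katsuki epoxidation of 2,2-dimethyl-2H-chromene-6-carbonitrile, then benzylic hydrogenolysis of the epoxide.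
- Ring order: the chroman ring is bought intact and the butenolide ring is closed last. No protecting groups are used.

Assumption: arylpyruvic acid derivatives are written as keto tautomers although they exist largely as Z-enols, and 2,2-dimethyl-2H-chromene-6-carbonitrile is taken as a catalogue starting material.

**Step 1**
Reactants: 1 3-(4-hydroxyphenyl)-2-oxopropanoic acid (4-hydroxyphenylpyruvic acid); 2 1,1,1,3,3,3-hexafluoropropan-2-ol
Product: 3 1,1,1,3,3,3-hexafluoropropan-2-yl 3-(4-hydroxyphenyl)-2-oxopropanoate
Conditions: 2 (10 equiv), DIC (1.1 equiv), DMAP (5 mol%), CH2Cl2, 0 °C → rt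
Reagents that add atoms: none
Why: Steglich esterification, in which the large excess of fluoroalcohol out-competes the phenol for the acyl-pyridinium; no stereocentre is involved.

**Step 2**
Reactants: 4 2,2-dimethyl-2H-chromene-6-carbonitrile
Product: 5 (3S,4S)-3,4-epoxy-2,2-dimethyl-3,4-dihydro-2H-chromene-6-carbonitrile
Conditions: (S,S)-N,N′-bis(3,5-di-tert-butylsalicylidene)-1,2-cyclohexanediaminomanganese chloride (trivalent manganese, 2 mol%), 4-phenylpyridine N-oxide (10 mol%), aq. NaOCl (pH 11.3, Na2HPO4), CH2Cl2, 0 °C
Reagents that add atoms: sodium hypochlorite, [Na+].[O-]Cl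
Why: Jacobsen–Katsuki epoxidation of a cis-disubstituted conjugated alkene, for which 2,2-dimethylchromenes are a standard high-selectivity substrate class; the (S,S)-catalyst delivers oxygen to one face to give the (3S,4S)-epoxide, which sets chroman C3 by C–O bond formation, and the nitrile is inert.

**Step 3**
Reactants: 5 (3S,4S)-3,4-epoxy-2,2-dimethyl-3,4-dihydro-2H-chromene-6-carbonitrile
Product: 6 (3S)-3-hydroxy-2,2-dimethyl-3,4-dihydro-2H-chromene-6-carbonitrile
Conditions: H2 (1 atm), 10% Pd/C, EtOAc, rt, stopped after 1 equiv uptake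
Reagents that add atoms: none
Why: Palladium-catalysed hydrogenolysis of an aryl epoxide cleaves only the benzylic C4–O bond, so the C3–O bond and its 3S configuration are kept, and an aryl nitrile survives 1 atm of hydrogen in a neutral aprotic solvent.

**Step 4**
Reactants: 6 (3S)-3-hydroxy-2,2-dimethyl-3,4-dihydro-2H-chromene-6-carbonitrile
Product: 8 (3S)-3-hydroxy-2,2-dimethyl-3,4-dihydro-2H-chromene-6-carbaldehyde, via bis-aluminated aldimine 7 (not isolated)
Conditions: i-Bu2AlH (2.5 equiv), CH2Cl2, −78 °C; then 1 M HCl, 0 °C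
Reagents that add atoms: water, O
Why: Partial reduction of a nitrile with i-Bu2AlH: one equivalent is taken up by the alcohol, the next adds once to the nitrile to give an aluminated aldimine that is stable at −78 °C and is hydrolysed to the aldehyde on acidic work-up; C3 is untouched.

**Step 5**
Reactants: 8 (3S)-3-hydroxy-2,2-dimethyl-3,4-dihydro-2H-chromene-6-carbaldehyde; 9 methyl 2-[(tert-butoxycarbonyl)amino]-2-(dimethoxyphosphoryl)acetate (racemic)
Product: 11 methyl 3-[(3S)-3-hydroxy-2,2-dimethyl-3,4-dihydro-2H-chromen-6-yl]-2-oxopropanoate, via Z-dehydroamino ester 10 (not isolated)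
Conditions: 1,1,3,3-tetramethylguanidine (1.3 equiv), THF, −78 °C → rt; then TFA/H2O (9:1), rt; aq. NaHCO3 work-up
Reagents that add atoms: water, O
Why: Horner–Wadsworth–Emmons olefination gives the Z-dehydroamino ester, and acid then removes the Boc group and hydrolyses the C–N bond in the same flask to leave the α-keto ester; the free secondary alcohol tolerates the guanidine base, and any trifluoroacetate ester is cleaved in the bicarbonate work-up.

**Step 6**
Reactants: 3 1,1,1,3,3,3-hexafluoropropan-2-yl 3-(4-hydroxyphenyl)-2-oxopropanoate; 11 methyl 3-[(3S)-3-hydroxy-2,2-dimethyl-3,4-dihydro-2H-chromen-6-yl]-2-oxopropanoate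
Product: 13 butyrolactone V [methyl (2R)-4-hydroxy-2-{[(3S)-3-hydroxy-2,2-dimethyl-3,4-dihydro-2H-chromen-6-yl]methyl}-3-(4-hydroxyphenyl)-5-oxo-2,5-dihydrofuran-2-carboxylate], via open-chain aldol adduct 12 (not isolated)
Conditions: squaramide Q (20 mol%, the pseudoenantiomer chosen for (2R)-13), 11 (1.0 equiv), 3 (1.6 equiv, added over 8 h), 4 Å MS, CH2Cl2/PhMe (1:1), −20 °C
Reagents that add atoms: none
Why: Proposed new method: a cross-selective, stereoselective aldol–lactonisation in which the ring-closing acyl C–O bond formation is the selectivity-determining event; catalyst Q is the bifunctional N-[3,5-bis(trifluoromethyl)phenyl]squaramide of 9-amino-9-deoxy-epi-quinidine or 9-amino-9-deoxy-epi-quinine, whose quinuclidine deprotonates the more acidic fluoroalkyl enol 3, so that 3 is the nucleophile and the less acidic 11 reacts through its keto form as the electrophile; addition of this stabilised enolate to a ketone is fast, reversible and thermodynamically uphill, so the tertiary aldolate 12 only goes forward when its oxygen closes onto the hexafluoroisopropyl ester, a step in which the squaramide N–H bonds hold the tetrahedral oxyanion and the quinuclidinium protonates the leaving fluoroalkoxide; aldolates in which 11 was the nucleophile carry only a methyl ester at the closing position and revert, which gives cross-selectivity, and slow addition of 3 suppresses its self-condensation; of the two diastereomeric aldolates the chiral pocket closes the one that gives the 2R quaternary carbon (catalyst control; the absolute sense cannot be predicted with confidence, and whichever pseudoenantiomer furnishes 13 is used), after which the product rests as its stable enol and cannot reopen; chroman C3 is remote and unaffected; the closest known reaction types are the amine-base-mediated homo-aldol–lactonisation of methyl arylpyruvates to 3-hydroxybutenolides and squaramide-catalysed addition–lactonisation cascades that turn over by loss of hexafluoroisopropanol.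

**Compound list**
1 | 3-(4-hydroxyphenyl)-2-oxopropanoic acid | O=C(O)C(=O)Cc1ccc(O)cc1 | starting material
2 | 1,1,1,3,3,3-hexafluoropropan-2-ol | OC(C(F)(F)F)C(F)(F)F | starting material
3 | 1,1,1,3,3,3-hexafluoropropan-2-yl 3-(4-hydroxyphenyl)-2-oxopropanoate | O=C(Cc1ccc(O)cc1)C(=O)OC(C(F)(F)F)C(F)(F)F | intermediate
4 | 2,2-dimethyl-2H-chromene-6-carbonitrile | CC1(C)C=Cc2cc(C#N)ccc2O1 | starting material
5 | (3S,4S)-3,4-epoxy-2,2-dimethyl-3,4-dihydro-2H-chromene-6-carbonitrile | N#Cc1ccc2c(c1)[C@@H]1O[C@@H]1C(C)(C)O2 | intermediate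
6 | (3S)-3-hydroxy-2,2-dimethyl-3,4-dihydro-2H-chromene-6-carbonitrile | N#Cc1ccc2c(c1)C[C@H](O)C(C)(C)O2 | intermediate
7 | (3S)-3-[(diisobutylalumanyl)oxy]-2,2-dimethyl-3,4-dihydro-2H-chromene-6-carbaldehyde N-(diisobutylalumanyl)imine (not isolated) | CC(C)C[Al](CC(C)C)N=Cc1ccc2c(c1)C[C@H](O[Al](CC(C)C)CC(C)C)C(C)(C)O2 | intermediate
8 | (3S)-3-hydroxy-2,2-dimethyl-3,4-dihydro-2H-chromene-6-carbaldehyde | O=Cc1ccc2c(c1)C[C@H](O)C(C)(C)O2 | intermediate
9 | methyl 2-[(tert-butoxycarbonyl)amino]-2-(dimethoxyphosphoryl)acetate (racemic) | COC(=O)C(NC(=O)OC(C)(C)C)P(=O)(OC)OC | starting material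
10 | methyl (Z)-2-[(tert-butoxycarbonyl)amino]-3-[(3S)-3-hydroxy-2,2-dimethyl-3,4-dihydro-2H-chromen-6-yl]prop-2-enoate (not isolated) | COC(=O)/C(NC(=O)OC(C)(C)C)=C/c1ccc2c(c1)C[C@H](O)C(C)(C)O2 | intermediate
11 | methyl 3-[(3S)-3-hydroxy-2,2-dimethyl-3,4-dihydro-2H-chromen-6-yl]-2-oxopropanoate | COC(=O)C(=O)Cc1ccc2c(c1)C[C@H](O)C(C)(C)O2 | intermediate
12 | 1-(1,1,1,3,3,3-hexafluoropropan-2-yl) 5-methyl (4R)-4-hydroxy-4-{[(3S)-3-hydroxy-2,2-dimethyl-3,4-dihydro-2H-chromen-6-yl]methyl}-3-(4-hydroxyphenyl)-2-oxopentanedioate (C3 unassigned; not isolated) | COC(=O)[C@@](O)(Cc1ccc2c(c1)C[C@H](O)C(C)(C)O2)C(c1ccc(O)cc1)C(=O)C(=O)OC(C(F)(F)F)C(F)(F)F | intermediate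
13 | butyrolactone V, methyl (2R)-4-hydroxy-2-{[(3S)-3-hydroxy-2,2-dimethyl-3,4-dihydro-2H-chromen-6-yl]methyl}-3-(4-hydroxyphenyl)-5-oxo-2,5-dihydrofuran-2-carboxylate | COC(=O)[C@]1(Cc2ccc3c(c2)C[C@H](O)C(C)(C)O3)OC(=O)C(O)=C1c1ccc(O)cc1 | target

**Totals**
Total step count: 6.
Longest linear sequence: 5 steps (steps 2, 3, 4, 5, 6, from 4 to 13).

**Three steps most likely to fail**

Step 6 (the proposed new step). It may give poor cross-selectivity or a low diastereomer ratio at the quaternary carbon. The fallback uses known chemistry, sets out from 1 and 11 and comes back at 13. Acid 1 is esterified with methanol and TMSCl to give methyl 3-(4-hydroxyphenyl)-2-oxopropanoate F1. F1 and 11 are then condensed with DBU in DMF at 0 °C → rt, the established base-mediated aldol–lactonisation of methyl arylpyruvates. This is unselective at the quaternary carbon and only statistically cross-selective. Compound 13 is separated from self-condensation products by chromatography. It is separated from its epimer at the quaternary carbon, methyl (2S)-4-hydroxy-2-{[(3S)-3-hydroxy-2,2-dimethyl-3,4-dihydro-2H-chromen-6-yl]methyl}-3-(4-hydroxyphenyl)-5-oxo-2,5-dihydrofuran-2-carboxylate F2, by preparative HPLC on a chiral stationary phase; the two are diastereomers because chroman C3 is already fixed as S.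

Step 1. The carbodiimide coupling of an unprotected phenolic arylpyruvic acid may give phenol-linked oligoesters or self-condensation. The fallback sets out from 1 and comes back at 13. Acid 1 is esterified without any coupling agent or acyl-transfer catalyst, by acid-catalysed esterification in neat 2,2,2-trifluoroethanol (cat. H2SO4, 3 Å MS, 70 °C), to give 2,2,2-trifluoroethyl 3-(4-hydroxyphenyl)-2-oxopropanoate F3. F3 takes the place of 3 in step 6 and is added more slowly, since trifluoroethoxide is a poorer leaving group and the rate gap to the methyl ester is smaller.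

Step 5. The one-flask olefination and hydrolysis may stall at the dehydroamino ester, or the keto ester may self-condense on isolation. The fallback sets out from 8 and comes back at 11. Aldehyde 8 is condensed with hydantoin (ethanolamine, H2O/EtOH, 90 °C) to give (5Z)-5-{[(3S)-3-hydroxy-2,2-dimethyl-3,4-dihydro-2H-chromen-6-yl]methylidene}imidazolidine-2,4-dione F4. F4 is hydrolysed with 20% aq. NaOH at reflux under nitrogen, then acidified cold with HCl, to give 3-[(3S)-3-hydroxy-2,2-dimethyl-3,4-dihydro-2H-chromen-6-yl]-2-oxopropanoic acid F5. F5 is esterified with methanol and TMSCl to give 11.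

**Further compounds**
F1 | step 6 | methyl 3-(4-hydroxyphenyl)-2-oxopropanoate | COC(=O)C(=O)Cc1ccc(O)cc1
F2 | step 6 | methyl (2S)-4-hydroxy-2-{[(3S)-3-hydroxy-2,2-dimethyl-3,4-dihydro-2H-chromen-6-yl]methyl}-3-(4-hydroxyphenyl)-5-oxo-2,5-dihydrofuran-2-carboxylate | COC(=O)[C@@]1(Cc2ccc3c(c2)C[C@H](O)C(C)(C)O3)OC(=O)C(O)=C1c1ccc(O)cc1
F3 | step 1 | 2,2,2-trifluoroethyl 3-(4-hydroxyphenyl)-2-oxopropanoate | O=C(Cc1ccc(O)cc1)C(=O)OCC(F)(F)F
F4 | step 5 | (5Z)-5-{[(3S)-3-hydroxy-2,2-dimethyl-3,4-dihydro-2H-chromen-6-yl]methylidene}imidazolidine-2,4-dione | O=C1N/C(=C\c2ccc3c(c2)C[C@H](O)C(C)(C)O3)C(=O)N1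
F5 | step 5 | 3-[(3S)-3-hydroxy-2,2-dimethyl-3,4-dihydro-2H-chromen-6-yl]-2-oxopropanoic acid | OC(=O)C(=O)Cc1ccc2c(c1)C[C@H](O)C(C)(C)O2
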